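**Retrosynthetic overview**

1. The (E)-stilbene C=C is cut last (Horner–Wadsworth–Emmons), leaving an aryl aldehyde that is carried as its dimethyl acetal; both phenols are carried as silyl ethers.
2. The CH2–CH2 bond of the propane chain is cut next: a 1,1-diarylethene (7) and a benzylic phosphate (11) are joined by an enantioselective CuH-catalysed anti-Markovnikov hydrobenzylation that forms this bond and the only stereocentre in one operation.
3. Enabling feature: the stereogenic CH carries a flat 4-methoxyphenyl ring and a 2,6-dimethoxyphenyl ring that its two ortho OMe groups twist out of plane, and its neighbour is an unsubstituted CH2, so the unit maps onto a terminal 1,1-diarylethene with two very different aryl groups; the other CH2 is benzylic on a ring with ortho-OMe and para-O, so it is a strongly activated electrophile.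
4. The alkene comes from lithiation of the ring C–H between the two OMe groups of 3,5-dimethoxybenzaldehyde dimethyl acetal, addition to 4'-methoxyacetophenone and dehydration.
5. No ring is formed in the route: all four benzene rings are bought, and the stilbene is added after the key step so that no second styrenic alkene competes for copper hydride.

Key step: step 7

Assumption: one enantiomer of DTBM-SEGPHOS is taken to deliver the (S) product in step 7; the sense of induction cannot be predicted with certainty for this alkene class, so that enantiomer would be chosen by trial.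

**Route**

Step 1
Reactants: 1 3,5-dimethoxybenzaldehyde
Product: 2 1-(dimethoxymethyl)-3,5-dimethoxybenzene
Conditions: HC(OMe)3, p-TsOH (cat.), MeOH, rt
Reagents that add atoms: trimethyl orthoformate, COC(OC)OC
Why: Acid-catalysed acetalisation, driven by the orthoformate as water scavenger, should mask the aldehyde against n-BuLi and copper hydride.

Step 2
Reactants: 2 1-(dimethoxymethyl)-3,5-dimethoxybenzene; 3 4'-methoxyacetophenone
Product: 5 rac-1-[4-(dimethoxymethyl)-2,6-dimethoxyphenyl]-1-(4-methoxyphenyl)ethan-1-ol, via aryllithium 4 (not isolated)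
Conditions: n-BuLi, THF, 0 °C; then 3, −78 °C → rt; H2O
Reagents that add atoms: none
Why: Directed ortho-metalation should occur only at the C–H flanked by both methoxy groups (most acidic, doubly chelated site), and 1,2-addition of the aryllithium to the ketone should give the tertiary carbinol, whose racemic centre is removed in step 3.

Step 3
Reactants: 5 rac-1-[4-(dimethoxymethyl)-2,6-dimethoxyphenyl]-1-(4-methoxyphenyl)ethan-1-ol
Product: 7 5-(dimethoxymethyl)-1,3-dimethoxy-2-[1-(4-methoxyphenyl)ethenyl]benzene, via tertiary mesylate 6 (not isolated)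
Conditions: MsCl, Et3N, DMAP (cat.), CH2Cl2, 0 °C → rt
Reagents that add atoms: none
Why: Sulfonylation of the doubly benzylic tertiary alcohol followed by spontaneous E1 elimination under basic conditions should give the single possible alkene (methyl is the only β-hydrogen source) without touching the acid-labile acetal.

Step 4
Reactants: 8 4-hydroxy-2-methoxybenzaldehyde
Product: 9 2-methoxy-4-[(triisopropylsilyl)oxy]benzaldehyde
Conditions: TIPSCl, imidazole, DMF, rt
Reagents that add atoms: triisopropylsilyl chloride, CC(C)[Si](Cl)(C(C)C)C(C)C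
Why: Standard phenol silylation; the bulky TIPS ether is chosen to survive borohydride, alkoxide and copper hydride.

Step 5
Reactants: 9 2-methoxy-4-[(triisopropylsilyl)oxy]benzaldehyde
Product: 10 {2-methoxy-4-[(triisopropylsilyl)oxy]phenyl}methanol
Conditions: NaBH4, MeOH, 0 °C
Reagents that add atoms: none
Why: Borohydride reduction of an aryl aldehyde to the benzylic alcohol is reliable and leaves the aryl silyl ether intact.

Step 6
Reactants: 10 {2-methoxy-4-[(triisopropylsilyl)oxy]phenyl}methanol
Product: 11 diethyl {2-methoxy-4-[(triisopropylsilyl)oxy]benzyl} phosphate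
Conditions: ClP(O)(OEt)2, Et3N, DMAP (cat.), CH2Cl2, 0 °C; Et3N-washed silica, used promptly
Reagents that add atoms: diethyl chlorophosphate, CCOP(=O)(Cl)OCC
Why: O-Phosphorylation should give a benzylic electrophile whose leaving group is slow to be reduced by copper hydride, while the ortho-OMe/para-O pattern keeps the benzylic carbon highly electrophilic.

Step 7
Reactants: 7 5-(dimethoxymethyl)-1,3-dimethoxy-2-[1-(4-methoxyphenyl)ethenyl]benzene; 11 diethyl {2-methoxy-4-[(triisopropylsilyl)oxy]benzyl} phosphate
Product: 13 {4-[(3S)-3-[4-(dimethoxymethyl)-2,6-dimethoxyphenyl]-3-(4-methoxyphenyl)propyl]-3-methoxyphenoxy}triisopropylsilane, via alkylcopper 12 (not isolated)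
Conditions: Cu(OAc)2 (cat.), DTBM-SEGPHOS (cat., the enantiomer that delivers (S)-13), (MeO)2MeSiH, LiOtBu, THF, 40 °C, slow addition of 11
Reagents that add atoms: none
Why: Proposed new method: the ligated copper hydride formed from Cu(OAc)2, the bisphosphine and the silane should add across the terminal alkene of 7 with copper on CH2 and hydride on the diaryl carbon (anti-Markovnikov hydrocupration, enantiodetermining), and the primary alkylcopper 12 should then displace the phosphate of 11 at the benzylic carbon by SN2-type oxidative addition and reductive elimination, after which LiOtBu and the silane regenerate Cu–H. The closest known reaction type is the CuH-catalysed enantioselective anti-Markovnikov hydrofunctionalisation of 1,1-disubstituted aryl alkenes (hydroamination, hydroallylation with allylic phosphates, hydromethylation with a methyl sulfonate), which has not been shown with a benzylic phosphate or with a 1,1-diarylethene. No ring is closed. The new stereocentre, the diarylmethine carbon, is set by the chiral ligand, which should distinguish the alkene faces through the coplanar 4-methoxyphenyl ring and the 2,6-dimethoxyphenyl ring held perpendicular by its two ortho methoxy groups. The step needs regioselectivity (copper on CH2, secured by the fully substituted diaryl carbon) and chemoselectivity for hydrocupration over direct reduction of 11 (secured by the phosphate leaving group and its slow addition). Acetal, aryl ethers and the silyl ether should be inert to silane and LiOtBu.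

Step 8
Reactants: 13 {4-[(3S)-3-[4-(dimethoxymethyl)-2,6-dimethoxyphenyl]-3-(4-methoxyphenyl)propyl]-3-methoxyphenoxy}triisopropylsilane
Product: 14 3,5-dimethoxy-4-[(1S)-1-(4-methoxyphenyl)-3-{2-methoxy-4-[(triisopropylsilyl)oxy]phenyl}propyl]benzaldehyde
Conditions: HCl (cat.), THF/H2O, rt
Reagents that add atoms: water, O
Why: Mild acid hydrolysis of the aryl dimethyl acetal should free the aldehyde while the aryl TIPS ether and the benzylic C–H stereocentre are inert to dilute acid.

Step 9
Reactants: 15 4-[(tert-butyldimethylsilyl)oxy]benzaldehyde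
Product: 16 {4-[(tert-butyldimethylsilyl)oxy]phenyl}methanol
Conditions: NaBH4, MeOH, 0 °C
Reagents that add atoms: none
Why: Borohydride reduction of the aryl aldehyde should give the benzylic alcohol without loss of the silyl ether.

Step 10
Reactants: 16 {4-[(tert-butyldimethylsilyl)oxy]phenyl}methanol
Product: 17 diethyl {4-[(tert-butyldimethylsilyl)oxy]benzyl}phosphonate
Conditions: ZnI2, P(OEt)3, THF, reflux
Reagents that add atoms: triethyl phosphite, CCOP(OCC)OCC
Why: The zinc iodide-mediated one-flask conversion of an electron-rich benzylic alcohol into its phosphonate (transesterification to the benzyl phosphite, then Michaelis–Arbuzov-type rearrangement) should give the olefination reagent directly.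

Step 11
Reactants: 14 3,5-dimethoxy-4-[(1S)-1-(4-methoxyphenyl)-3-{2-methoxy-4-[(triisopropylsilyl)oxy]phenyl}propyl]benzaldehyde; 17 diethyl {4-[(tert-butyldimethylsilyl)oxy]benzyl}phosphonate
Product: 19 tert-butyl{4-[(E)-2-{3,5-dimethoxy-4-[(1S)-1-(4-methoxyphenyl)-3-{2-methoxy-4-[(triisopropylsilyl)oxy]phenyl}propyl]phenyl}ethenyl]phenoxy}dimethylsilane, via phosphonate carbanion 18 (not isolated)
Conditions: 17, NaH, 15-crown-5 (cat.), THF, 0 °C; then 14, 0 °C → rt
Reagents that add atoms: none
Why: Horner–Wadsworth–Emmons olefination of an aromatic aldehyde with a benzylphosphonate anion should give the (E)-stilbene, and the stereocentre should hold because its C–H lies in the plane of the 2,6-dimethoxyphenyl ring and is not acidified by the para-formyl group.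

Step 12
Reactants: 19 tert-butyl{4-[(E)-2-{3,5-dimethoxy-4-[(1S)-1-(4-methoxyphenyl)-3-{2-methoxy-4-[(triisopropylsilyl)oxy]phenyl}propyl]phenyl}ethenyl]phenoxy}dimethylsilane
Product: 20 4-[(3S)-3-{4-[(E)-2-(4-hydroxyphenyl)ethenyl]-2,6-dimethoxyphenyl}-3-(4-methoxyphenyl)propyl]-3-methoxyphenol (CNP0182684.1)
Conditions: TBAF, AcOH, THF, 0 °C → rt
Reagents that add atoms: none
Why: Fluoride-mediated desilylation should cleave both aryl silyl ethers in one operation, the acetic acid buffer keeping the electron-rich stilbene phenoxide from side reactions.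

**Compound list**

1 | 3,5-dimethoxybenzaldehyde | COc1cc(C=O)cc(OC)c1 | starting material
2 | 1-(dimethoxymethyl)-3,5-dimethoxybenzene | COc1cc(C(OC)OC)cc(OC)c1 | intermediate
3 | 4'-methoxyacetophenone | COc1ccc(C(C)=O)cc1 | starting material
4 | [4-(dimethoxymethyl)-2,6-dimethoxyphenyl]lithium (formed in the flask) | [Li]c1c(OC)cc(C(OC)OC)cc1OC | intermediate
5 | rac-1-[4-(dimethoxymethyl)-2,6-dimethoxyphenyl]-1-(4-methoxyphenyl)ethan-1-ol | COc1ccc(C(C)(O)c2c(OC)cc(C(OC)OC)cc2OC)cc1 | intermediate
6 | 1-[4-(dimethoxymethyl)-2,6-dimethoxyphenyl]-1-(4-methoxyphenyl)ethyl methanesulfonate (formed in the flask) | COc1ccc(C(C)(OS(C)(=O)=O)c2c(OC)cc(C(OC)OC)cc2OC)cc1 | intermediate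
7 | 5-(dimethoxymethyl)-1,3-dimethoxy-2-[1-(4-methoxyphenyl)ethenyl]benzene | COc1ccc(C(=C)c2c(OC)cc(C(OC)OC)cc2OC)cc1 | intermediate
8 | 4-hydroxy-2-methoxybenzaldehyde | COc1cc(O)ccc1C=O | starting material
9 | 2-methoxy-4-[(triisopropylsilyl)oxy]benzaldehyde | COc1cc(O[Si](C(C)C)(C(C)C)C(C)C)ccc1C=O | intermediate
10 | {2-methoxy-4-[(triisopropylsilyl)oxy]phenyl}methanol | COc1cc(O[Si](C(C)C)(C(C)C)C(C)C)ccc1CO | intermediate
11 | diethyl {2-methoxy-4-[(triisopropylsilyl)oxy]benzyl} phosphate | CCOP(=O)(OCC)OCc1ccc(O[Si](C(C)C)(C(C)C)C(C)C)cc1OC | intermediate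
12 | (S)-{2-[4-(dimethoxymethyl)-2,6-dimethoxyphenyl]-2-(4-methoxyphenyl)ethyl}copper(I), bisphosphine ligand omitted (formed in the flask) | COc1ccc([C@H](C[Cu])c2c(OC)cc(C(OC)OC)cc2OC)cc1 | intermediate
13 | {4-[(3S)-3-[4-(dimethoxymethyl)-2,6-dimethoxyphenyl]-3-(4-methoxyphenyl)propyl]-3-methoxyphenoxy}triisopropylsilane | COc1ccc([C@H](CCc2ccc(O[Si](C(C)C)(C(C)C)C(C)C)cc2OC)c2c(OC)cc(C(OC)OC)cc2OC)cc1 | intermediate
14 | 3,5-dimethoxy-4-[(1S)-1-(4-methoxyphenyl)-3-{2-methoxy-4-[(triisopropylsilyl)oxy]phenyl}propyl]benzaldehyde | COc1ccc([C@H](CCc2ccc(O[Si](C(C)C)(C(C)C)C(C)C)cc2OC)c2c(OC)cc(C=O)cc2OC)cc1 | intermediate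
15 | 4-[(tert-butyldimethylsilyl)oxy]benzaldehyde | CC(C)(C)[Si](C)(C)Oc1ccc(C=O)cc1 | starting material
16 | {4-[(tert-butyldimethylsilyl)oxy]phenyl}methanol | CC(C)(C)[Si](C)(C)Oc1ccc(CO)cc1 | intermediate
17 | diethyl {4-[(tert-butyldimethylsilyl)oxy]benzyl}phosphonate | CCOP(=O)(OCC)Cc1ccc(O[Si](C)(C)C(C)(C)C)cc1 | intermediate
18 | sodium salt of the benzylic carbanion of 17 (formed in the flask) | CCOP(=O)(OCC)[CH-]c1ccc(O[Si](C)(C)C(C)(C)C)cc1.[Na+] | intermediate
19 | tert-butyl{4-[(E)-2-{3,5-dimethoxy-4-[(1S)-1-(4-methoxyphenyl)-3-{2-methoxy-4-[(triisopropylsilyl)oxy]phenyl}propyl]phenyl}ethenyl]phenoxy}dimethylsilane | COc1ccc([C@H](CCc2ccc(O[Si](C(C)C)(C(C)C)C(C)C)cc2OC)c2c(OC)cc(/C=C/c3ccc(O[Si](C)(C)C(C)(C)C)cc3)cc2OC)cc1 | intermediate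
20 | 4-[(3S)-3-{4-[(E)-2-(4-hydroxyphenyl)ethenyl]-2,6-dimethoxyphenyl}-3-(4-methoxyphenyl)propyl]-3-methoxyphenol | COc1ccc([C@H](CCc2ccc(O)cc2OC)c2c(OC)cc(/C=C/c3ccc(O)cc3)cc2OC)cc1 | target

**Step count and risks**

Total step count: 12. Longest linear sequence: 7 steps (1, 2, 3, 7, 8, 11, 12).

Step 7 (Proposed new method). The alkylcopper may not be intercepted by the benzylic phosphate quickly enough, so that copper hydride reduces the phosphate directly or the alkene is merely hydrogenated; hydrocupration of the hindered, electron-rich alkene may also be slow. The fallback sets out from 7 and 10, comes back at 13, and uses only known chemistry. Alkene 7 is hydroborated with pinacolborane under CuCl/DTBM-SEGPHOS/KOtBu (the ligand enantiomer that leads to the 2S product; asymmetric hydroboration of a 1,1-disubstituted aryl alkene, same enantiodetermining hydrocupration) to give the primary pinacol boronic ester F1. Alcohol 10 is acylated with N,N-diisopropylcarbamoyl chloride (Et3N, toluene, reflux) to give the benzylic carbamate F2. Deprotonation with s-BuLi/TMEDA (Et2O, −78 °C) gives the lithiated carbamate F3, which is trapped by F1 as the lithium boronate complex F4. On warming, 1,2-metallate rearrangement with loss of the carbamate forms the same CH2–CH2 bond and gives the secondary benzylic boronic ester F5 (both epimers at the boron-bearing carbon, which is of no consequence). Protodeboronation with TBAF·3H2O removes boron and also the silyl group to give the phenol F6, which is re-silylated (TIPSCl, imidazole, DMF) to 13.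

Step 2. The hindered, basic aryllithium may enolise the acetophenone instead of adding to it, returning both partners after quench. The fallback sets out from 2 (through aryllithium 4) and comes back at 5. The aryllithium is acylated with N,4-dimethoxy-N-methylbenzamide (Weinreb ketone synthesis) to give the non-enolisable benzophenone F7, and methylmagnesium bromide (THF, 0 °C) is then added to its carbonyl group to give carbinol 5.

Step 11. The basic phosphonate anion may strip the aryl silyl ethers before olefination, may add sluggishly because it is electron-rich, or may erode the doubly benzylic centre through the vinylogous enolate of the aldehyde. The fallback sets out from 14 and comes back at 19. Takai olefination of 14 (CHI3, CrCl2, THF, 0 °C → rt) under non-basic conditions gives the (E)-vinyl iodide F8. Suzuki–Miyaura coupling of F8 with {4-[(tert-butyldimethylsilyl)oxy]phenyl}boronic acid (Pd(PPh3)4, K3PO4, THF/H2O, 40 °C) then gives 19 with retention of the alkene geometry.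

**Further compounds**

F1 | step 7 | 2-{(2S)-2-[4-(dimethoxymethyl)-2,6-dimethoxyphenyl]-2-(4-methoxyphenyl)ethyl}-4,4,5,5-tetramethyl-1,3,2-dioxaborolane | COc1ccc([C@H](CB2OC(C)(C)C(C)(C)O2)c2c(OC)cc(C(OC)OC)cc2OC)cc1
F2 | step 7 | 2-methoxy-4-[(triisopropylsilyl)oxy]benzyl N,N-diisopropylcarbamate | COc1cc(O[Si](C(C)C)(C(C)C)C(C)C)ccc1COC(=O)N(C(C)C)C(C)C
F3 | step 7 | α-lithiated 2-methoxy-4-[(triisopropylsilyl)oxy]benzyl N,N-diisopropylcarbamate | [Li]C(OC(=O)N(C(C)C)C(C)C)c1ccc(O[Si](C(C)C)(C(C)C)C(C)C)cc1OC
F4 | step 7 | lithium boronate complex of F1 and F3 | COc1ccc([C@H](C[B-]2(C(OC(=O)N(C(C)C)C(C)C)c3ccc(O[Si](C(C)C)(C(C)C)C(C)C)cc3OC)OC(C)(C)C(C)(C)O2)c2c(OC)cc(C(OC)OC)cc2OC)cc1.[Li+]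
F5 | step 7 | 2-{(3S)-3-[4-(dimethoxymethyl)-2,6-dimethoxyphenyl]-3-(4-methoxyphenyl)-1-{2-methoxy-4-[(triisopropylsilyl)oxy]phenyl}propyl}-4,4,5,5-tetramethyl-1,3,2-dioxaborolane (both C-1 epimers) | COc1ccc([C@H](CC(B2OC(C)(C)C(C)(C)O2)c2ccc(O[Si](C(C)C)(C(C)C)C(C)C)cc2OC)c2c(OC)cc(C(OC)OC)cc2OC)cc1
F6 | step 7 | 4-[(3S)-3-[4-(dimethoxymethyl)-2,6-dimethoxyphenyl]-3-(4-methoxyphenyl)propyl]-3-methoxyphenol | COc1ccc([C@H](CCc2ccc(O)cc2OC)c2c(OC)cc(C(OC)OC)cc2OC)cc1
F7 | step 2 | [4-(dimethoxymethyl)-2,6-dimethoxyphenyl](4-methoxyphenyl)methanone | COc1ccc(C(=O)c2c(OC)cc(C(OC)OC)cc2OC)cc1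
F8 | step 11 | {4-[(3S)-3-{4-[(E)-2-iodoethenyl]-2,6-dimethoxyphenyl}-3-(4-methoxyphenyl)propyl]-3-methoxyphenoxy}triisopropylsilane | COc1ccc([C@H](CCc2ccc(O[Si](C(C)C)(C(C)C)C(C)C)cc2OC)c2c(OC)cc(/C=C/I)cc2OC)cc1
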